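## Retrosynthetic overview

- The target is numbered as a cyclohepta[b]furan: O1, C2 lactone carbonyl, C3 methylidene-bearing carbon, ring fusion C3a/C8a, C4 methylene, C5 ketone, C6 methyl carbon, C7 carbinol, C8 acyloxy carbon. Late disconnections: the C7 enone from an allylic carbinol (oxidation, Nozaki–Hiyama–Kishi addition to a C7 aldehyde); C7–OH and C4–H2 from SmI2 cleavage of a C4–O–C7 ether bridge; the C8 ester by acylation; the lactone by palladium cyclocarbonylation of a C3a-ethynyl/C8a-hydroxy pair.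
- Key disconnection C7–C8: the seven-membered ring is closed by the Cope rearrangement of a cis-divinylcyclopropane, made in the same flask from a 2,3-disubstituted furan and a dioxygenated vinylcarbenoid (formal (4+3) cycloaddition). Cyclopropane strain pays for the quaternary C7.
- Enabling feature: C8a(O) flanked by C8(O) and C3a is a 3-siloxy-4-alkoxy vinylcarbenoid in disguise (C3a is the carbenoid carbon, its ester carbon becomes C3). C4–C5–C6–C7, with the tertiary oxygen on C7 and the methyl on C6, is a 3-methylfuran whose ring oxygen becomes the C7 hydroxyl.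
- Ring order: oxygen-bridged seven-membered ring (step 6), then the lactone ring (step 16), then the bridge is opened (step 21).

Key step: step 6

Assumption: the route is written for the Rh2(PTAD)4 enantiomer that delivers the carbenoid to the furan face that gives 9 as drawn; the sense of induction is set by the catalyst enantiomer, and both are available.

Locants and abbreviations: compounds 9–20 are numbered as 8-oxabicyclo[3.2.1]octanes; their C1, C2, C3, C4, C5, C6, C7 become C4, C3a, C8a, C8, C7, C6, C5 of the target. "Syn" and "anti" refer to the oxygen bridge. TBS = tert-butyldimethylsilyl, TBDPS = tert-butyldiphenylsilyl, TES = triethylsilyl, PMB = 4-methoxybenzyl, Bpin = pinacolboryl.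

## Route

Step 1
Reactants: 1 methyl 3-methylfuran-2-carboxylate
Product: 2 (3-methylfuran-2-yl)methanol
Conditions: LiAlH4, Et2O, 0 °C
Reagents that add atoms: none
Why: Hydride reduction of the ester to the primary alcohol; the furan ring is inert to LiAlH4.

Step 2
Reactants: 2 (3-methylfuran-2-yl)methanol
Product: 3 tert-butyl[(3-methylfuran-2-yl)methoxy]diphenylsilane
Conditions: TBDPSCl, imidazole, DMF, rt
Reagents that add atoms: tert-butyl(chloro)diphenylsilane, CC(C)(C)[Si](Cl)(c1ccccc1)c1ccccc1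
Why: Standard silylation of a primary alcohol; the robust silyl ether masks the future C7 side-chain carbon until step 15.

Step 3
Reactants: 4 methyl 4-chloro-3-oxobutanoate
Product: 5 methyl 4-[(4-methoxyphenyl)methoxy]-3-oxobutanoate
Conditions: 4-methoxybenzyl alcohol, NaH (2.2 equiv), THF, 0 °C to rt
Reagents that add atoms: 4-methoxybenzyl alcohol, COc1ccc(CO)cc1
Why: Williamson-type displacement of the γ-chloride by the alkoxide on the sodium enolate of the β-keto ester, a standard entry to 4-alkoxyacetoacetates.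

Step 4
Reactants: 5 methyl 4-[(4-methoxyphenyl)methoxy]-3-oxobutanoate
Product: 6 methyl 2-diazo-4-[(4-methoxyphenyl)methoxy]-3-oxobutanoate
Conditions: 4-acetamidobenzenesulfonyl azide, Et3N, MeCN, 0 °C to rt
Reagents that add atoms: 4-acetamidobenzenesulfonyl azide, CC(=O)Nc1ccc(cc1)S(=O)(=O)N=[N+]=[N-]
Why: Regitz diazo transfer to the activated methylene of a β-keto ester.

Step 5
Reactants: 6 methyl 2-diazo-4-[(4-methoxyphenyl)methoxy]-3-oxobutanoate
Product: 7 methyl (3Z)-3-[(tert-butyldimethylsilyl)oxy]-2-diazo-4-[(4-methoxyphenyl)methoxy]but-3-enoate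
Conditions: TBSOTf, Et3N, CH2Cl2, 0 °C
Reagents that add atoms: tert-butyldimethylsilyl trifluoromethanesulfonate, CC(C)(C)[Si](C)(C)OS(=O)(=O)C(F)(F)F
Why: Soft enolisation and O-silylation of the diazo keto ester, the standard route to siloxyvinyldiazoacetates; the Z enol ether (PMB-oxy cis to TBS-oxy, trans to the diazo carbon) is the expected isomer.

Step 6
Reactants: 3 tert-butyl[(3-methylfuran-2-yl)methoxy]diphenylsilane; 7 methyl (3Z)-3-[(tert-butyldimethylsilyl)oxy]-2-diazo-4-[(4-methoxyphenyl)methoxy]but-3-enoate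
Product: 9 oxygen-bridged cycloheptadiene (methyl 3-TBS-oxy-4-PMB-oxy-5-(TBDPS-oxymethyl)-6-methyl-8-oxabicyclo[3.2.1]octa-2,6-diene-2-carboxylate; PMB-oxy anti), via cis-divinylcyclopropane 8 (not isolated)
Conditions: Rh2(PTAD)4 (dirhodium tetrakis[(1-adamantyl)(N-phthalimido)acetate], 1 mol %, used as whichever enantiomer gives 9), 3 (1.5 equiv), slow addition of 7, hexanes, 25 °C then 65 °C
Reagents that add atoms: none
Why: The dirhodium carboxylate turns 7 into a donor/acceptor vinylcarbenoid that cyclopropanates the only unhindered double bond of furan 3 (C4=C5, carbenoid carbon to C5) to give the endo-vinyl cyclopropane 8, whose strain then drives a boat-type [3,3] (Cope) shift that joins the alkoxy-bearing vinyl terminus to the substituted furan carbon, which is the C7–C8 bond of the target. The closest known reaction is the tandem cyclopropanation/Cope rearrangement of siloxyvinyldiazoacetates with furans (formal (4+3) cycloaddition), which also gives quaternary bridgeheads from 2,5-disubstituted furans. Ring closures: the cyclopropane by carbene [2+1] addition, the seven-membered ring by the sigmatropic shift, in which the furan oxygen ends as the one-atom bridge. Stereocontrol: the bridge fixes the two bridgeheads relative to each other, the Z enol ether of 7 and the boat transition state place the PMB-oxy group on C4 anti to the bridge (C8 relative to C7 of the target), and the chiral carboxylate ligands choose the furan face and so the absolute configuration. The step needs regioselectivity between the two furan double bonds, secured by the fully substituted C2=C3 bond, and cyclopropanation in preference to zwitterionic opening of the furan, for which the 3-siloxy group on the carbenoid is the known remedy.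

Step 7
Reactants: 9 oxygen-bridged cycloheptadiene
Product: 10 enol triflate (3-trifluoromethanesulfonyloxy analogue of 9)
Conditions: CsF, PhNTf2, DME, rt
Reagents that add atoms: N-phenylbis(trifluoromethanesulfonimide), O=S(=O)(N(c1ccccc1)S(=O)(=O)C(F)(F)F)C(F)(F)F
Why: Fluoride unmasks the β-keto ester enolate from the silyl enol ether and PhNTf2 traps it on oxygen (enol triflate formation); the stabilised enolate does not open the bridge at rt.

Step 8
Reactants: 10 enol triflate
Product: 11 methyl 4-PMB-oxy-5-(TBDPS-oxymethyl)-6-methyl-8-oxabicyclo[3.2.1]octa-2,6-diene-2-carboxylate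
Conditions: Pd(OAc)2 (5 mol %), PPh3, HCO2H, Et3N, DMF, 60 °C
Reagents that add atoms: none
Why: Palladium-catalysed formate reduction of a vinyl triflate gives the β-unsubstituted enoate; the isolated trisubstituted alkene and the allylic ethers are untouched.

Step 9
Reactants: 11 bicyclic enoate
Product: 13 β-hydroxy ester (methyl 3-hydroxy-4-PMB-oxy-5-(TBDPS-oxymethyl)-6-methyl-8-oxabicyclo[3.2.1]oct-6-ene-2-carboxylate; 3-OH syn; 2-ester and 4-ether anti), via pinacol boronate 12 (not isolated)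
Conditions: CuCl (5 mol %), Xantphos, NaOtBu (10 mol %), B2pin2, MeOH, THF, rt; then NaBO3·4H2O, THF/H2O
Reagents that add atoms: bis(pinacolato)diboron, CC1(C)OB(OC1(C)C)B1OC(C)(C)C(C)(C)O1; sodium perborate, O[B-]1(O)OO[B-](O)(O)OO1.[Na+].[Na+]
Why: Copper-catalysed conjugate borylation of the enoate should occur from the open face syn to the bridge and away from the anti PMB-oxy group, and stereoretentive C–B oxidation then sets C3 (C8a of the target), while protonation of the copper enolate leaves the ester equatorial (C3a).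

Step 10
Reactants: 13 β-hydroxy ester
Product: 14 3-O-TES ether of 13
Conditions: TESOTf, 2,6-lutidine, CH2Cl2, −78 to 0 °C
Reagents that add atoms: triethylsilyl trifluoromethanesulfonate, CC[Si](CC)(CC)OS(=O)(=O)C(F)(F)F
Why: Silyl triflate protection of a hindered secondary alcohol, needed so that only the other two hydroxyls are oxidised in step 13.

Step 11
Reactants: 14 TES ether
Product: 16 7-exo alcohol (methyl 7-hydroxy-6-methyl-4-PMB-oxy-3-TES-oxy-5-(TBDPS-oxymethyl)-8-oxabicyclo[3.2.1]octane-2-carboxylate; 6-methyl endo), via alkylborane 15 (not isolated)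
Conditions: BH3·THF, THF, 0 °C; then NaBO3·4H2O, H2O, rt
Reagents that add atoms: borane–tetrahydrofuran, B.C1CCOC1; sodium perborate, O[B-]1(O)OO[B-](O)(O)OO1.[Na+].[Na+]
Why: Hydroboration–oxidation puts boron on the less substituted C7 from the exo face (syn to the bridge), giving the 7-exo alcohol and, for now, the 6-endo methyl group; the ester is reduced far more slowly.

Step 12
Reactants: 16 7-exo alcohol
Product: 17 diol (2-hydroxymethyl analogue of 16)
Conditions: LiAlH4, THF, 0 °C
Reagents that add atoms: none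
Why: Hydride reduction of the methyl ester to the primary alcohol; silyl and PMB ethers survive.

Step 13
Reactants: 17 diol
Product: 18 keto aldehyde (7-oxo-2-carbaldehyde; 6-methyl still endo)
Conditions: Dess–Martin periodinane (3 equiv), CH2Cl2, rt
Reagents that add atoms: none
Why: Dess–Martin oxidation of both free hydroxyls in one operation, giving the C5 ketone of the target and the aldehyde needed for homologation.

Step 14
Reactants: 18 keto aldehyde
Product: 19 alkynyl ketone (2-ethynyl-6-methyl-4-PMB-oxy-3-TES-oxy-5-(TBDPS-oxymethyl)-8-oxabicyclo[3.2.1]octan-7-one; 6-methyl exo)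
Conditions: dimethyl (1-diazo-2-oxopropyl)phosphonate, K2CO3, MeOH, 0 °C to rt, 16 h
Reagents that add atoms: dimethyl (1-diazo-2-oxopropyl)phosphonate, CC(=O)C(=[N+]=[N-])P(=O)(OC)OC
Why: Seyferth–Gilbert homologation with the Ohira–Bestmann reagent converts only the aldehyde into the terminal alkyne, and methoxide should equilibrate the ketone α-carbon C6 to the more stable exo-methyl epimer (C6 of the target), the bridgehead on the other side being unable to enolise.

Step 15
Reactants: 19 alkynyl ketone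
Product: 20 diol (2-ethynyl-3-hydroxy-5-(hydroxymethyl)-6-methyl-4-PMB-oxy-8-oxabicyclo[3.2.1]octan-7-one)
Conditions: HF·pyridine, THF/pyridine, 0 °C to rt
Reagents that add atoms: none
Why: Acidic fluoride removes both silyl ethers without generating alkoxides; the PMB ether, alkyne and ketone are stable.

Step 16
Reactants: 20 diol
Product: 21 oxygen-bridged α-methylene lactone (4,7-epoxy-7-(hydroxymethyl)-6-methyl-3-methylidene-8-PMB-oxy-hexahydrocyclohepta[b]furan-2,5-dione; trans ring fusion)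
Conditions: PdCl2 (5 mol %), SnCl2 (5 mol %), PPh3 (10 mol %), CO (8 atm), MeCN, 75 °C
Reagents that add atoms: carbon monoxide, [C-]#[O+]
Why: Palladium-catalysed cyclocarbonylation of a homopropargylic alcohol (Norton lactone synthesis) gives the trans-fused α-methylene-γ-butyrolactone from the trans-diequatorial hydroxyl/ethynyl pair with no change at any stereocentre; the remote primary hydroxyl cannot reach the alkyne.

Step 17
Reactants: 21 lactone alcohol
Product: 22 bridgehead aldehyde (7-formyl analogue of 21)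
Conditions: Dess–Martin periodinane, CH2Cl2, rt
Reagents that add atoms: none
Why: Dess–Martin oxidation of the primary alcohol to a non-enolisable α-alkoxy aldehyde.

Step 18
Reactants: 22 bridgehead aldehyde
Product: 23 C8 alcohol (8-hydroxy analogue of 22)
Conditions: DDQ, CH2Cl2/pH 7 buffer, 0 °C
Reagents that add atoms: none
Why: Oxidative cleavage of the PMB ether under neutral conditions; the methylene lactone, aldehyde and ketone are inert to DDQ.

Step 19
Reactants: 23 C8 alcohol; 24 (2R)-2-methylbutanoic acid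
Product: 25 C8 (2R)-2-methylbutanoate of 23
Conditions: DCC, DMAP, CH2Cl2, 0 °C to rt
Reagents that add atoms: none
Why: Steglich esterification of the only free hydroxyl, now flanked by the tied-back lactone oxygen and a formyl-bearing carbon and so less hindered than earlier in the route; the acid stereocentre is carried in unchanged.

Step 20
Reactants: 25 ester aldehyde; 26 (1E)-1-bromoprop-1-ene
Product: 27 allylic alcohol (7-[(2E)-1-hydroxybut-2-enyl] analogue; either carbinol epimer)
Conditions: CrCl2 (6 equiv), NiCl2 (2 mol %), DMSO/DMF, rt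
Reagents that add atoms: none
Why: Nozaki–Hiyama–Kishi coupling adds the alkenylchromium only to the aldehyde with retention of the E geometry, sparing ketone, ester and methylene lactone; the new carbinol centre is destroyed in step 22.

Step 21
Reactants: 27 allylic alcohol
Product: 28 ring-opened diol (7-hydroxy-7-[(2E)-1-hydroxybut-2-enyl] cycloheptanone; all ring stereocentres as in the target)
Conditions: SmI2 (2.5 equiv), THF/MeOH, −78 °C
Reagents that add atoms: none
Why: SmI2 reductive cleavage of an α-alkoxy ketone: the C5 ketyl expels the C4–O bond and the samarium enolate is protonated by MeOH, releasing the C7 tertiary hydroxyl and the C4 methylene without touching C6.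

Step 22
Reactants: 28 ring-opened diol
Product: 29 target, (3aR,6R,7S,8S,8aR)-7-[(2E)-but-2-enoyl]-7-hydroxy-6-methyl-3-methylidene-2,5-dioxooctahydro-2H-cyclohepta[b]furan-8-yl (2R)-2-methylbutanoate
Conditions: IBX, DMSO, rt
Reagents that add atoms: none
Why: IBX oxidises the secondary allylic alcohol of the 1,2-diol to the enone without glycol cleavage; the tertiary alcohol cannot be oxidised.

## Compound list

1 | methyl 3-methylfuran-2-carboxylate | COC(=O)c1occc1C | starting material
2 | (3-methylfuran-2-yl)methanol | Cc1ccoc1CO | intermediate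
3 | tert-butyl[(3-methylfuran-2-yl)methoxy]diphenylsilane | Cc1ccoc1CO[Si](c1ccccc1)(c1ccccc1)C(C)(C)C | intermediate
4 | methyl 4-chloro-3-oxobutanoate | COC(=O)CC(=O)CCl | starting material
5 | methyl 4-[(4-methoxyphenyl)methoxy]-3-oxobutanoate | COC(=O)CC(=O)COCc1ccc(OC)cc1 | intermediate
6 | methyl 2-diazo-4-[(4-methoxyphenyl)methoxy]-3-oxobutanoate | COC(=O)C(=[N+]=[N-])C(=O)COCc1ccc(OC)cc1 | intermediate
7 | methyl (3Z)-3-[(tert-butyldimethylsilyl)oxy]-2-diazo-4-[(4-methoxyphenyl)methoxy]but-3-enoate | COC(=O)C(=[N+]=[N-])/C(O[Si](C)(C)C(C)(C)C)=C/OCc1ccc(OC)cc1 | intermediate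
8 | cis-divinylcyclopropane (not isolated): methyl 6-[(Z)-1-TBS-oxy-2-PMB-oxyethenyl]-3-(TBDPS-oxymethyl)-4-methyl-2-oxabicyclo[3.1.0]hex-3-ene-6-carboxylate, vinyl group endo | COC(=O)[C@@]1(/C(O[Si](C)(C)C(C)(C)C)=C/OCc3ccc(OC)cc3)[C@@H]2OC(CO[Si](c4ccccc4)(c4ccccc4)C(C)(C)C)=C(C)[C@H]12 | intermediate
9 | methyl 3-TBS-oxy-4-PMB-oxy-5-(TBDPS-oxymethyl)-6-methyl-8-oxabicyclo[3.2.1]octa-2,6-diene-2-carboxylate, PMB-oxy anti to the bridge | COc1ccc(CO[C@H]2C(O[Si](C)(C)C(C)(C)C)=C(C(=O)OC)[C@H]3C=C(C)[C@@]2(O3)CO[Si](c4ccccc4)(c4ccccc4)C(C)(C)C)cc1 | intermediate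
10 | enol triflate: 3-trifluoromethanesulfonyloxy analogue of 9 | COc1ccc(CO[C@H]2C(OS(=O)(=O)C(F)(F)F)=C(C(=O)OC)[C@H]3C=C(C)[C@@]2(O3)CO[Si](c4ccccc4)(c4ccccc4)C(C)(C)C)cc1 | intermediate
11 | methyl 4-PMB-oxy-5-(TBDPS-oxymethyl)-6-methyl-8-oxabicyclo[3.2.1]octa-2,6-diene-2-carboxylate | COc1ccc(CO[C@H]2C=C(C(=O)OC)[C@H]3C=C(C)[C@@]2(O3)CO[Si](c4ccccc4)(c4ccccc4)C(C)(C)C)cc1 | intermediate
12 | pinacol boronate (not isolated): 3-Bpin syn to the bridge, 2-ester anti | COc1ccc(CO[C@H]2[C@H](B5OC(C)(C)C(C)(C)O5)[C@@H](C(=O)OC)[C@H]3C=C(C)[C@@]2(O3)CO[Si](c4ccccc4)(c4ccccc4)C(C)(C)C)cc1 | intermediate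
13 | methyl 3-hydroxy-4-PMB-oxy-5-(TBDPS-oxymethyl)-6-methyl-8-oxabicyclo[3.2.1]oct-6-ene-2-carboxylate, 3-OH syn, 2-ester and 4-ether anti | COc1ccc(CO[C@H]2[C@H](O)[C@@H](C(=O)OC)[C@H]3C=C(C)[C@@]2(O3)CO[Si](c4ccccc4)(c4ccccc4)C(C)(C)C)cc1 | intermediate
14 | 3-O-TES ether of 13 | COc1ccc(CO[C@H]2[C@H](O[Si](CC)(CC)CC)[C@@H](C(=O)OC)[C@H]3C=C(C)[C@@]2(O3)CO[Si](c4ccccc4)(c4ccccc4)C(C)(C)C)cc1 | intermediate
15 | alkylborane (not isolated): 7-exo-boryl, 6-endo-methyl | COc1ccc(CO[C@H]2[C@H](O[Si](CC)(CC)CC)[C@@H](C(=O)OC)[C@H]3[C@H](B)[C@@H](C)[C@@]2(O3)CO[Si](c4ccccc4)(c4ccccc4)C(C)(C)C)cc1 | intermediate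
16 | methyl 7-exo-hydroxy-6-endo-methyl-4-PMB-oxy-3-TES-oxy-5-(TBDPS-oxymethyl)-8-oxabicyclo[3.2.1]octane-2-carboxylate | COc1ccc(CO[C@H]2[C@H](O[Si](CC)(CC)CC)[C@@H](C(=O)OC)[C@H]3[C@H](O)[C@@H](C)[C@@]2(O3)CO[Si](c4ccccc4)(c4ccccc4)C(C)(C)C)cc1 | intermediate
17 | diol: 2-hydroxymethyl analogue of 16 | COc1ccc(CO[C@H]2[C@H](O[Si](CC)(CC)CC)[C@@H](CO)[C@H]3[C@H](O)[C@@H](C)[C@@]2(O3)CO[Si](c4ccccc4)(c4ccccc4)C(C)(C)C)cc1 | intermediate
18 | keto aldehyde: 6-endo-methyl-7-oxo-4-PMB-oxy-3-TES-oxy-5-(TBDPS-oxymethyl)-8-oxabicyclo[3.2.1]octane-2-carbaldehyde | COc1ccc(CO[C@H]2[C@H](O[Si](CC)(CC)CC)[C@@H](C=O)[C@H]3C(=O)[C@@H](C)[C@@]2(O3)CO[Si](c4ccccc4)(c4ccccc4)C(C)(C)C)cc1 | intermediate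
19 | 2-ethynyl-6-exo-methyl-4-PMB-oxy-3-TES-oxy-5-(TBDPS-oxymethyl)-8-oxabicyclo[3.2.1]octan-7-one | COc1ccc(CO[C@H]2[C@H](O[Si](CC)(CC)CC)[C@@H](C#C)[C@H]3C(=O)[C@H](C)[C@@]2(O3)CO[Si](c4ccccc4)(c4ccccc4)C(C)(C)C)cc1 | intermediate
20 | 2-ethynyl-3-hydroxy-5-(hydroxymethyl)-6-exo-methyl-4-PMB-oxy-8-oxabicyclo[3.2.1]octan-7-one | COc1ccc(CO[C@H]2[C@H](O)[C@@H](C#C)[C@H]3C(=O)[C@H](C)[C@@]2(O3)CO)cc1 | intermediate
21 | 4,7-epoxy-7-(hydroxymethyl)-6-methyl-3-methylidene-8-PMB-oxy-hexahydrocyclohepta[b]furan-2,5-dione, C3a, C6, C7, C8, C8a as in the target | COc1ccc(CO[C@H]2[C@@H]3OC(=O)C(=C)[C@H]3[C@H]4C(=O)[C@H](C)[C@@]2(O4)CO)cc1 | intermediate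
22 | 7-formyl analogue of 21 | COc1ccc(CO[C@H]2[C@@H]3OC(=O)C(=C)[C@H]3[C@H]4C(=O)[C@H](C)[C@@]2(O4)C=O)cc1 | intermediate
23 | 4,7-epoxy-7-formyl-8-hydroxy-6-methyl-3-methylidene-hexahydrocyclohepta[b]furan-2,5-dione | O[C@H]1[C@@H]2OC(=O)C(=C)[C@H]2[C@H]3C(=O)[C@H](C)[C@@]1(O3)C=O | intermediate
24 | (2R)-2-methylbutanoic acid | CC[C@@H](C)C(=O)O | starting material
25 | C8 (2R)-2-methylbutanoate of 23 | CC[C@@H](C)C(=O)O[C@H]1[C@@H]2OC(=O)C(=C)[C@H]2[C@H]3C(=O)[C@H](C)[C@@]1(O3)C=O | intermediate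
26 | (1E)-1-bromoprop-1-ene | C/C=C/Br | starting material
27 | 4,7-epoxy-7-[(2E)-1-hydroxybut-2-enyl] lactone ester, carbinol epimers | CC[C@@H](C)C(=O)O[C@H]1[C@@H]2OC(=O)C(=C)[C@H]2[C@H]3C(=O)[C@H](C)[C@@]1(O3)C(O)/C=C/C | intermediate
28 | (3aR,6R,7R,8S,8aR)-7-hydroxy-7-[(2E)-1-hydroxybut-2-enyl]-6-methyl-3-methylidene-2,5-dioxooctahydrocyclohepta[b]furan-8-yl (2R)-2-methylbutanoate, carbinol epimers | CC[C@@H](C)C(=O)O[C@H]1[C@@H]2OC(=O)C(=C)[C@H]2CC(=O)[C@H](C)[C@@]1(O)C(O)/C=C/C | intermediate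
29 | (3aR,6R,7S,8S,8aR)-7-[(2E)-but-2-enoyl]-7-hydroxy-6-methyl-3-methylidene-2,5-dioxooctahydro-2H-cyclohepta[b]furan-8-yl (2R)-2-methylbutanoate | C=C1C(=O)O[C@@H]2[C@@H]1CC(=O)[C@H](C)[C@@](O)(C(=O)/C=C/C)[C@H]2OC(=O)[C@H](C)CC | target

## Step count and risks

Total steps: 22. Longest linear sequence: 20 steps (4 to 29, steps 3–22).

**Step 6.** The chiral carboxylate ligands may not discriminate the two faces of this trisubstituted furan well enough in the cyclopropanation, which is the event that fixes the absolute configuration; the Cope step, which has to form a quaternary–tertiary bond, may also lag behind. Fallback: auxiliary control with an achiral catalyst. Setting out from 5, transesterification with (R)-pantolactone (DMAP cat., toluene, reflux) should give the pantolactone β-keto ester F1. Diazo transfer gives the diazo ester F2, and TBSOTf/Et3N gives the Z silyl enol ether F3. Rh2(O2CC7H15)4 (dirhodium tetraoctanoate) with furan 3 in hexanes at reflux should then give, through the divinylcyclopropane F4, the pantolactone cycloadduct F5, from which the minor diastereomer is removed by chromatography. TBAF/AcOH gives the β-keto ester F6, exchange of the auxiliary for methanol (MeOH, DMAP, toluene, reflux) gives the methyl β-keto ester F7, and NaH/PhNTf2 returns to the route at enol triflate 10.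

**Step 14.** Under methoxide the aldehyde enolate can expel the oxygen bridge (E1cB), and with the ketone already present the opened enal may be consumed by retro-aldol or conjugate addition instead of re-closing; epimerisation at C6 may also stop short. Fallback: keep the ketone absent during the basic homologation and epimerise afterwards with an amidine base. Setting out from 17, TEMPO/PhI(OAc)2 should oxidise only the primary alcohol to the hydroxy aldehyde F8. A short Ohira–Bestmann homologation at 0 °C gives the alkynol F9, and Dess–Martin oxidation gives the 6-endo-methyl ketone F10. DBU in toluene then equilibrates C6 and comes back to the route at 19.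

**Step 21.** Electron transfer to the α-methylene lactone (conjugate reduction or ketyl–olefin coupling) may compete with cleavage of the ether bridge, and the liberated samarium alkoxide may trigger retro-aldol opening. Fallback: mask the exocyclic alkene as an amine adduct. Setting out from 27, Me2NH in THF should give the dimethylaminomethyl lactone F11, which carries no reducible alkene. SmI2/MeOH at −78 °C then opens the bridge to the amino diol F12. MeI gives the trimethylammonium iodide F13, and aqueous NaHCO3 eliminates trimethylamine to come back to the route at 28.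

## Further compounds

F1 | step 6 | (3R)-4,4-dimethyl-2-oxooxolan-3-yl 4-[(4-methoxyphenyl)methoxy]-3-oxobutanoate | COc1ccc(COCC(=O)CC(=O)O[C@H]2C(=O)OCC2(C)C)cc1
F2 | step 6 | (3R)-4,4-dimethyl-2-oxooxolan-3-yl 2-diazo-4-[(4-methoxyphenyl)methoxy]-3-oxobutanoate | COc1ccc(COCC(=O)C(=[N+]=[N-])C(=O)O[C@H]2C(=O)OCC2(C)C)cc1
F3 | step 6 | (3R)-4,4-dimethyl-2-oxooxolan-3-yl (3Z)-3-TBS-oxy-2-diazo-4-PMB-oxybut-3-enoate | COc1ccc(CO/C=C(O[Si](C)(C)C(C)(C)C)/C(=[N+]=[N-])C(=O)O[C@H]2C(=O)OCC2(C)C)cc1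
F4 | step 6 | pantolactone ester analogue of divinylcyclopropane 8 (not isolated) | CC1(C)COC(=O)[C@@H]1OC(=O)[C@@]2(/C(O[Si](C)(C)C(C)(C)C)=C/OCc3ccc(OC)cc3)[C@@H]4OC(CO[Si](c5ccccc5)(c5ccccc5)C(C)(C)C)=C(C)[C@H]24
F5 | step 6 | pantolactone ester analogue of cycloadduct 9 | COc1ccc(CO[C@H]2C(O[Si](C)(C)C(C)(C)C)=C(C(=O)O[C@H]5C(=O)OCC5(C)C)[C@H]3C=C(C)[C@@]2(O3)CO[Si](c4ccccc4)(c4ccccc4)C(C)(C)C)cc1
F6 | step 6 | pantolactone 3-oxo-4-PMB-oxy-5-(TBDPS-oxymethyl)-6-methyl-8-oxabicyclo[3.2.1]oct-6-ene-2-carboxylate (β-keto ester, C2 enolisable) | COc1ccc(CO[C@H]2C(=O)C(C(=O)O[C@H]5C(=O)OCC5(C)C)[C@H]3C=C(C)[C@@]2(O3)CO[Si](c4ccccc4)(c4ccccc4)C(C)(C)C)cc1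
F7 | step 6 | methyl 3-oxo-4-PMB-oxy-5-(TBDPS-oxymethyl)-6-methyl-8-oxabicyclo[3.2.1]oct-6-ene-2-carboxylate (β-keto ester, C2 enolisable) | COc1ccc(CO[C@H]2C(=O)C(C(=O)OC)[C@H]3C=C(C)[C@@]2(O3)CO[Si](c4ccccc4)(c4ccccc4)C(C)(C)C)cc1
F8 | step 14 | 7-exo-hydroxy-6-endo-methyl-4-PMB-oxy-3-TES-oxy-5-(TBDPS-oxymethyl)-8-oxabicyclo[3.2.1]octane-2-carbaldehyde | COc1ccc(CO[C@H]2[C@H](O[Si](CC)(CC)CC)[C@@H](C=O)[C@H]3[C@H](O)[C@@H](C)[C@@]2(O3)CO[Si](c4ccccc4)(c4ccccc4)C(C)(C)C)cc1
F9 | step 14 | 2-ethynyl-6-endo-methyl-4-PMB-oxy-3-TES-oxy-5-(TBDPS-oxymethyl)-8-oxabicyclo[3.2.1]octan-7-exo-ol | COc1ccc(CO[C@H]2[C@H](O[Si](CC)(CC)CC)[C@@H](C#C)[C@H]3[C@H](O)[C@@H](C)[C@@]2(O3)CO[Si](c4ccccc4)(c4ccccc4)C(C)(C)C)cc1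
F10 | step 14 | 6-endo-methyl epimer of 19 | COc1ccc(CO[C@H]2[C@H](O[Si](CC)(CC)CC)[C@@H](C#C)[C@H]3C(=O)[C@@H](C)[C@@]2(O3)CO[Si](c4ccccc4)(c4ccccc4)C(C)(C)C)cc1
F11 | step 21 | 3-[(dimethylamino)methyl] adduct of 27 (C3 epimers) | CC[C@@H](C)C(=O)O[C@H]1[C@@H]2OC(=O)C(CN(C)C)[C@H]2[C@H]3C(=O)[C@H](C)[C@@]1(O3)C(O)/C=C/C
F12 | step 21 | 3-[(dimethylamino)methyl] adduct of 28 (C3 epimers) | CC[C@@H](C)C(=O)O[C@H]1[C@@H]2OC(=O)C(CN(C)C)[C@H]2CC(=O)[C@H](C)[C@@]1(O)C(O)/C=C/C
F13 | step 21 | trimethylammonium iodide derived from F12 | CC[C@@H](C)C(=O)O[C@H]1[C@@H]2OC(=O)C(C[N+](C)(C)C)[C@H]2CC(=O)[C@H](C)[C@@]1(O)C(O)/C=C/C.[I-]
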